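Step 1 runs both ways, so it cannot carry all the Z of this flask into X.G; the question is how the Z divides.

Z 1.2 M; G 1.80 M; L 1.20 M; time 3.0 h

    X + G ⇌ X.G (K1 = 1.1 L mol⁻¹, k1 = 0.0065 L mol⁻¹ s⁻¹)
    L + G → L.G (k2 = 0.0071 L mol⁻¹ s⁻¹)
    X + L → X.L (k3 = 0.0051 L mol⁻¹ s⁻¹)
    Z ⇌ X, rate k4*(cs4 - [X]) while solid is left; crystals form when [X] > cs4 (cs4 = 0.71 M, k4 = 0.0070 s⁻¹)

* the state of affairs at 3.0 h: stopped, and by what, or still going (for what has run out or reacted, a solid counts together with what of it has only dissolved) (all of Z has reacted / forward and back rates have come level / G has run out first / it is still moving)
* how much X.G there is at 3.0 h, in percent of the Z charged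
* how much X there is at 3.0 h, in percent of the Z charged

- solid, in amounts per volume of the solution: Z
- at the start none of Z is in solution
- what has only dissolved of Z counts as not reacted
- X means what is dissolved; the solid is not counted in it
- the reaction counts as stopped when no species that holds the Z changes by six tenths of a point or more over the second half of the time
- run time (flask): 3.0 h

The number I want is N, the X.G held per X once this flask is at rest, which at balance of step 1 is K1 times [G]. L goes first: its half-life against G as charged is 0.90 min, short against the run. Dissolution, with nothing drawing on X, closes half the gap between [X] and the solubility in 1.65 min, which is a time for that gap and not a half-life of Z. As a rough guess, then, while L lasts I take [X] near 0.355 M and [G] near 1.20 M. The selectivity factor, X.L made per L.G, is then 0.212, which gives 0.210 M of X.L. That leaves 0.990 M of Z for X and X.G, and 0.810 M of G not bound to L.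

At balance, [G] is that amount divided by 1 + K1[X]. With [X] at the solubility, [G] is 0.455 M, which makes 0.355 M of X.G. So [X] is really 0.634 M, and a second round gives [G] = 0.477 M. N moves from 0.500 to 0.525, the X.G held per X at rest, so one number nearly serves; the rough part is the X.L. Split by N, y_P is 28.4 % and y_A is 54.1 %. The back step's half-life is 1.96 min, short against the run, so I expect: forward and back rates have come level.

The forecast says forward and back rates have come level, with 27.7 % and 58.8 %, a higher X than mine, on the ground that “3 h is far longer than every remaining time scale”.

The simulation gives forward and back rates have come level, with 27.9 % and 57.5 %.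

In this flask at 3.00 h, step 1 relaxes with a half-life of 0.871 min, short against the 3.0 h of the run; its backward turnover is 98 % of the forward one, and the flask reads 0.485 X.G per X against my N of 0.525. In the neighbour flask with 0.48 M of L, I reckon 0.0674 M of X.L, two rounds give N = 0.968, and that flask ends with 45.6 % of X.G against 50.7 % of X, a reading of 0.899.

The numbers of this flask come from no measurement.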